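A direct plan would assemble the open chain as the racemic trienol A1 by addition of a geranyl metal to a four-carbon enal, set the oxirane by Sharpless kinetic resolution to give the epoxy alcohol A2, and invert the carbinol by Mitsunobu esterification to give the senecioate A3.
It would then turn the chain ends into the allylic chloride and epoxy aldehyde functions of the chloro epoxy aldehyde A4, close the ten-membered ring by intramolecular palladium/zinc carbonyl allylation to give the germacradienol A5, and finish by hydrogenation and acetylation.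
Its weakest steps would be: (a) the ring closure by carbonyl allylation, which would have to form the ten-membered ring at high dilution and set C-6 and C-7 at once, guided only by ring conformation, on the most precious material;
(b) the kinetic resolution followed by Mitsunobu inversion, which would discard half of the material and then need an SN2 displacement at a carbinol beside a fully substituted oxirane carbon;
(c) the site-selective allylic chlorination of one of three trisubstituted alkenes (and the late selective hydrogenation), steps that would add no stereocentre.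

**Plan of the new route.**
The carbocycle is read as a cyclodeca-1,5-diene, C-10=C-1–C-2–C-3–C-4=C-5 (C-4=C-5 being the oxirane precursor), which is the retron of a Cope rearrangement.
Cutting C-2–C-3 and joining C-5–C-10 gives a cyclohexane (C-5 to C-10) that already carries C-6 and C-7; C-10 is its carbinol carbon and is methylated later through the enol triflate.
Ring order: cyclohexane, ten-membered ring by four-atom ring expansion, oxirane.
Nothing is cyclised end to end, resolved or inverted by SN2: one chair sets C-3 and both alkene geometries, and the isopropyl group is present from step 1.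
A 6α-hydroxyl matched with C-3 directs the epoxidation and is then corrected by oxidation and chelate-controlled reduction.

Key step: step 9

Remark: ring atoms carry the germacrane numbers of the target (C-1 to C-15) in every Why line; the cyclohexane intermediates contain C-5 to C-10, and their systematic names use their own locants.
Remark: the 1,5-dienes 19 to 21 are kept at or below room temperature (Cope back-reaction) and away from acid (transannular cyclisation).
Assumption: the (S)-configured diarylprolinol ether gives the (2S)-aldehyde in step 1, as in related enamine α-functionalisations; if the sense were opposite, the (R) catalyst would be used.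

Step 1
Reactants: 1 3-methylbutanal; 2 but-3-en-2-one
Product: 4 (4S)-4-(propan-2-yl)cyclohex-2-en-1-one, via keto aldehyde 3 (not isolated)
Conditions: (S)-2-[methoxy(diphenyl)methyl]pyrrolidine (5 mol %), ethyl 3,4-dihydroxybenzoate (20 mol %), neat, 4 °C; then LiOH, i-PrOH, rt
Reagents that add atoms: none
Why: Enamine-catalysed Michael addition of the aldehyde to the enone (the catalyst shields one face of the E-enamine and so sets C-7) followed by intramolecular aldol condensation (Robinson-type annulation) should give the 4-substituted cyclohexenone without touching the new stereocentre.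

Step 2
Reactants: 4 (4S)-4-(propan-2-yl)cyclohex-2-en-1-one
Product: 5 (4S)-2-iodo-4-(propan-2-yl)cyclohex-2-en-1-one
Conditions: I2, pyridine, CH2Cl2, 0 °C to rt
Reagents that add atoms: iodine, II
Why: α-Iodination of the enone (pyridine-mediated addition–elimination) places the halide on C-5 and leaves the γ-stereocentre alone.

Step 3
Reactants: 6 (4-methoxyphenyl)methanol; 7 trichloroethene
Product: 8 1-({[(E)-1,2-dichloroethenyl]oxy}methyl)-4-methoxybenzene
Conditions: KH, THF, 0 °C to rt
Reagents that add atoms: none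
Why: Nucleophilic vinylic substitution of trichloroethene by the potassium alkoxide (elimination–addition, first stage of the ynol ether synthesis from trichloroethene) should give the (E)-dichlorovinyl ether.

Step 4
Reactants: 8 1-({[(E)-1,2-dichloroethenyl]oxy}methyl)-4-methoxybenzene
Product: 10 1-methoxy-4-[(prop-1-yn-1-yloxy)methyl]benzene, via lithium alkynyl ether 9 (not isolated)
Conditions: n-BuLi (2.2 equiv), THF, −78 to −40 °C; then MeI, DMPU, −78 °C to rt
Reagents that add atoms: iodomethane, CI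
Why: Dehydrochlorination and chlorine–lithium exchange give the lithium alkoxyacetylide, whose C-alkylation with iodomethane should give the 1-alkoxypropyne, used without heating because benzylic ynol ethers rearrange when warmed.

Step 5
Reactants: 10 1-methoxy-4-[(prop-1-yn-1-yloxy)methyl]benzene; 5 (4S)-2-iodo-4-(propan-2-yl)cyclohex-2-en-1-one
Product: 12 (4S)-2-[(1E)-1-[(4-methoxyphenyl)methoxy]prop-1-en-2-yl]-4-(propan-2-yl)cyclohex-2-en-1-one, via alkenylboronate 11 (not isolated)
Conditions: HBpin, Cp2Zr(H)Cl (5 mol %), Et3N (5 mol %), CH2Cl2, rt; then 5, Pd(dppf)Cl2 (5 mol %), Cs2CO3, THF/H2O, 40 °C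
Reagents that add atoms: pinacolborane, CC1(C)OBOC1(C)C
Why: syn-Hydroboration of the ynol ether puts boron on the carbon β to oxygen (H and B cis, hence O and B trans), and Suzuki–Miyaura coupling with the α-iodoenone goes with retention, which fixes the (E)-enol ether that step 9 needs.

Step 6
Reactants: 12 (4S)-2-[(1E)-1-[(4-methoxyphenyl)methoxy]prop-1-en-2-yl]-4-(propan-2-yl)cyclohex-2-en-1-one
Product: 14 (2R,3S,4S)-3-hydroxy-2-[(1E)-1-[(4-methoxyphenyl)methoxy]prop-1-en-2-yl]-4-(propan-2-yl)cyclohexan-1-one, via boryl ketone 13 (not isolated)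
Conditions: B2pin2, CuCl (5 mol %), Xantphos (5 mol %), NaOt-Bu (10 mol %), MeOH (2 equiv), THF, rt; then NaBO3·4H2O, THF/H2O, rt
Reagents that add atoms: bis(pinacolato)diboron, CC1(C)OB(OC1(C)C)B1OC(C)(C)C(C)(C)O1; sodium perborate, [Na+].[O-]OB=O
Why: Copper-catalysed conjugate borylation should add boron to C-6 anti to the neighbouring isopropyl group, oxidation of the C–B bond goes with retention, and C-5 (α to the carbonyl and allylic, hence easily epimerised) should settle trans to the hydroxyl in the all-equatorial ketone.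

Step 7
Reactants: 14 (2R,3S,4S)-3-hydroxy-2-[(1E)-1-[(4-methoxyphenyl)methoxy]prop-1-en-2-yl]-4-(propan-2-yl)cyclohexan-1-one
Product: 15 (2R,3S,4S)-3-[(tert-butyldimethylsilyl)oxy]-2-[(1E)-1-[(4-methoxyphenyl)methoxy]prop-1-en-2-yl]-4-(propan-2-yl)cyclohexan-1-one
Conditions: TBSOTf, 2,6-lutidine, CH2Cl2, −78 °C
Reagents that add atoms: tert-butyldimethylsilyl trifluoromethanesulfonate, CC(C)(C)[Si](C)(C)OS(=O)(=O)C(F)(F)F
Why: Silyl ether formation at the hindered secondary alcohol blocks retro-aldol and β-elimination paths and creates no stereocentre.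

Step 8
Reactants: 15 (2R,3S,4S)-3-[(tert-butyldimethylsilyl)oxy]-2-[(1E)-1-[(4-methoxyphenyl)methoxy]prop-1-en-2-yl]-4-(propan-2-yl)cyclohexan-1-one
Product: 16 (1R,2R,3S,4S)-3-[(tert-butyldimethylsilyl)oxy]-1-ethenyl-2-[(1E)-1-[(4-methoxyphenyl)methoxy]prop-1-en-2-yl]-4-(propan-2-yl)cyclohexan-1-ol
Conditions: CH2=CHMgBr, CeCl3, THF, −78 °C
Reagents that add atoms: vinylmagnesium bromide, C=C[Mg]Br
Why: 1,2-Addition of the non-basic organocerium reagent to the enolisable ketone should occur from the equatorial direction, away from the axial hydrogens on C-6 and C-8, which places the vinyl group trans to the alkenyl group on C-5 (all carbon and silyloxy substituents equatorial, hydroxyl axial).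

Step 9
Reactants: 16 (1R,2R,3S,4S)-3-[(tert-butyldimethylsilyl)oxy]-1-ethenyl-2-[(1E)-1-[(4-methoxyphenyl)methoxy]prop-1-en-2-yl]-4-(propan-2-yl)cyclohexan-1-ol
Product: 19 (1(10)Z,3S,4E,6S,7S)-6-[(tert-butyldimethylsilyl)oxy]-3-[(4-methoxyphenyl)methoxy]-14-norgermacra-1(10),4-dien-10-yl trifluoromethanesulfonate, via potassium alkoxide 17 (not isolated), via potassium enolate 18 (not isolated)
Conditions: KH, 18-crown-6, THF, 0 °C to rt; then N-(5-chloropyridin-2-yl)bis(trifluoromethanesulfonyl)imide, −78 to 0 °C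
Reagents that add atoms: N-(5-chloropyridin-2-yl)bis(trifluoromethanesulfonyl)imide, FC(F)(F)S(=O)(=O)N(c1ccc(Cl)cn1)S(=O)(=O)C(F)(F)F
Why: Deprotonation gives alkoxide 17, which undergoes an anionic oxy-Cope rearrangement ([3,3]-sigmatropic shift through a chair transition state, driven by the change from alkoxide to enolate): the C-5–C-10 bond of the cyclohexane breaks as C-2–C-3 forms, and enolate 18 is sulfonylated on oxygen in the same flask. The closest known reaction type is the alkoxide-accelerated ring expansion of trans-1,2-dialkenylcyclohexanols to (E)-cyclodec-5-enones, long used for germacranes. The ten-membered ring is closed by a four-atom ring expansion of the six-membered ring (C-1 to C-4 are inserted between C-10 and C-5), not by an end-to-end cyclisation. In the all-equatorial chair the ring bonds to C-9 and C-6 stay equatorial, so the enolate has C-9 trans to C-2 (the later (E)-1(10)-alkene; Z in 19 only because the triflate oxygen outranks C-9) and the new C-4=C-5 bond is E, while the (E)-enol ether places its oxygen equatorial on the forming C-3, whose configuration (3S) is therefore dictated by C-5 and C-10, both relayed from C-7. The step needs the concerted path to win over fragmentation and the enolate to survive until trapped: the ground-state chair of 17 is already the reactive conformer, the enolate carbon has no β-leaving group (the C-3 ether is γ to it), and the secondary silyl ether is not expected to migrate to the hindered tertiary alkoxide.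

Step 10
Reactants: 19 (1(10)Z,3S,4E,6S,7S)-6-[(tert-butyldimethylsilyl)oxy]-3-[(4-methoxyphenyl)methoxy]-14-norgermacra-1(10),4-dien-10-yl trifluoromethanesulfonate
Product: 20 (1(10)E,3S,4E,6S,7S)-6-[(tert-butyldimethylsilyl)oxy]-3-[(4-methoxyphenyl)methoxy]germacra-1(10),4-diene
Conditions: MeMgBr, Fe(acac)3 (5 mol %), THF/NMP, −30 °C
Reagents that add atoms: methylmagnesium bromide, C[Mg]Br
Why: Iron-catalysed cross-coupling (Kumada type) of the enol triflate with the methyl Grignard reagent should replace the triflate by C-14 with retention of the double-bond geometry fixed in step 9.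

Step 11
Reactants: 20 (1(10)E,3S,4E,6S,7S)-6-[(tert-butyldimethylsilyl)oxy]-3-[(4-methoxyphenyl)methoxy]germacra-1(10),4-diene
Product: 21 (1(10)E,3S,4E,6S,7S)-3-[(4-methoxyphenyl)methoxy]germacra-1(10),4-dien-6-ol
Conditions: TBAF, THF, 0 °C to rt
Reagents that add atoms: none
Why: Fluoride desilylation should free the 6α-hydroxyl under non-acidic conditions, as the acid-sensitive 1,5-diene requires.

Step 12
Reactants: 21 (1(10)E,3S,4E,6S,7S)-3-[(4-methoxyphenyl)methoxy]germacra-1(10),4-dien-6-ol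
Product: 22 (1(10)E,3S,4R,5R,6S,7S)-4,5-epoxy-3-[(4-methoxyphenyl)methoxy]germacr-1(10)-en-6-ol
Conditions: VO(acac)2 (5 mol %), t-BuOOH, CH2Cl2, 0 °C
Reagents that add atoms: tert-butyl hydroperoxide, CC(C)(C)OO
Why: Sharpless vanadium-catalysed hydroxyl-directed epoxidation touches only the allylic 4,5-alkene, and because the C-4 methyl group is cis to C-6 the carbinol hydrogen eclipses the double bond (allylic 1,3-strain), so that in the one rotamer where the hydroxyl (and the C-3 ether) lie on the outer, accessible face of the (E)-alkene oxygen is delivered to give the threo epoxy alcohol with the (4R,5R) oxirane of the target.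

Step 13
Reactants: 22 (1(10)E,3S,4R,5R,6S,7S)-4,5-epoxy-3-[(4-methoxyphenyl)methoxy]germacr-1(10)-en-6-ol
Product: 23 (1(10)E,3S,4R,5S,7S)-4,5-epoxy-3-[(4-methoxyphenyl)methoxy]germacr-1(10)-en-6-one
Conditions: Dess–Martin periodinane, NaHCO3, CH2Cl2, 0 °C
Reagents that add atoms: none
Why: Buffered Dess–Martin oxidation should erase the auxiliary C-6 configuration without epimerising C-7 or opening the oxirane (the C-5 descriptor changes only through the priority rules).

Step 14
Reactants: 23 (1(10)E,3S,4R,5S,7S)-4,5-epoxy-3-[(4-methoxyphenyl)methoxy]germacr-1(10)-en-6-one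
Product: 24 (1(10)E,3S,4R,5R,6R,7S)-4,5-epoxy-3-[(4-methoxyphenyl)methoxy]germacr-1(10)-en-6-ol
Conditions: Zn(BH4)2, Et2O, −20 °C
Reagents that add atoms: none
Why: Chelation-controlled reduction of the α,β-epoxy ketone (zinc bridges the carbonyl and oxirane oxygens and hydride enters from the open face of the chelate) is the standard route to erythro epoxy alcohols and should give the 6R carbinol, cis to the isopropyl group on the untouched C-7.

Step 15
Reactants: 24 (1(10)E,3S,4R,5R,6R,7S)-4,5-epoxy-3-[(4-methoxyphenyl)methoxy]germacr-1(10)-en-6-ol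
Product: 25 (1(10)E,3S,4R,5R,6R,7S)-4,5-epoxy-3-[(4-methoxyphenyl)methoxy]germacr-1(10)-en-6-yl acetate
Conditions: Ac2O, pyridine, DMAP (cat.), CH2Cl2, rt
Reagents that add atoms: acetic anhydride, CC(=O)OC(C)=O
Why: DMAP-catalysed acetylation of the secondary alcohol proceeds with retention.

Step 16
Reactants: 25 (1(10)E,3S,4R,5R,6R,7S)-4,5-epoxy-3-[(4-methoxyphenyl)methoxy]germacr-1(10)-en-6-yl acetate
Product: 26 (1(10)E,3S,4R,5R,6R,7S)-6-acetoxy-4,5-epoxygermacr-1(10)-en-3-ol
Conditions: DDQ, CH2Cl2/pH 7 phosphate buffer, 0 °C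
Reagents that add atoms: none
Why: Oxidative cleavage of the p-methoxybenzyl ether by DDQ under buffered conditions should free the C-3 hydroxyl without touching the oxirane, the acetate or the trisubstituted alkene.

Step 17
Reactants: 26 (1(10)E,3S,4R,5R,6R,7S)-6-acetoxy-4,5-epoxygermacr-1(10)-en-3-ol
Product: 27 (1(10)E,3S,4R,5R,6R,7S)-6-acetoxy-4,5-epoxygermacr-1(10)-en-3-yl 3-methylbut-2-enoate (CNP0267399.1)
Conditions: 3-methylbut-2-enoyl chloride, pyridine, DMAP (cat.), CH2Cl2, 0 °C
Reagents that add atoms: 3-methylbut-2-enoyl chloride, CC(C)=CC(Cl)=O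
Why: DMAP-catalysed acylation installs the senecioate with retention at C-3, and pyridine at 0 °C (no trialkylamine) should keep the acyl group from slipping to the β,γ-unsaturated isomer through the vinylketene.

**Compound list**

1 | 3-methylbutanal | CC(C)CC=O | starting material
2 | but-3-en-2-one | CC(=O)C=C | starting material
3 | (2S)-5-oxo-2-(propan-2-yl)hexanal | O=C[C@H](C(C)C)CCC(C)=O | intermediate
4 | (4S)-4-(propan-2-yl)cyclohex-2-en-1-one | O=C1C=C[C@H](C(C)C)CC1 | intermediate
5 | (4S)-2-iodo-4-(propan-2-yl)cyclohex-2-en-1-one | O=C1C(I)=C[C@H](C(C)C)CC1 | intermediate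
6 | (4-methoxyphenyl)methanol | COc1ccc(CO)cc1 | starting material
7 | trichloroethene | ClC=C(Cl)Cl | starting material
8 | 1-({[(E)-1,2-dichloroethenyl]oxy}methyl)-4-methoxybenzene | COc1ccc(CO/C(Cl)=C\Cl)cc1 | intermediate
9 | lithium 2-[(4-methoxyphenyl)methoxy]ethynide | COc1ccc(COC#C[Li])cc1 | intermediate
10 | 1-methoxy-4-[(prop-1-yn-1-yloxy)methyl]benzene | COc1ccc(COC#CC)cc1 | intermediate
11 | 2-[(1Z)-1-[(4-methoxyphenyl)methoxy]prop-1-en-2-yl]-4,4,5,5-tetramethyl-1,3,2-dioxaborolane | COc1ccc(CO/C=C(\C)B2OC(C)(C)C(C)(C)O2)cc1 | intermediate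
12 | (4S)-2-[(1E)-1-[(4-methoxyphenyl)methoxy]prop-1-en-2-yl]-4-(propan-2-yl)cyclohex-2-en-1-one | O=C1C(/C(C)=C/OCc2ccc(OC)cc2)=C[C@H](C(C)C)CC1 | intermediate
13 | (2S,3S,4R)-2-[(1E)-1-[(4-methoxyphenyl)methoxy]prop-1-en-2-yl]-4-(propan-2-yl)-3-(4,4,5,5-tetramethyl-1,3,2-dioxaborolan-2-yl)cyclohexan-1-one | O=C1[C@H](/C(C)=C/OCc2ccc(OC)cc2)[C@@H](B2OC(C)(C)C(C)(C)O2)[C@H](C(C)C)CC1 | intermediate
14 | (2R,3S,4S)-3-hydroxy-2-[(1E)-1-[(4-methoxyphenyl)methoxy]prop-1-en-2-yl]-4-(propan-2-yl)cyclohexan-1-one | O=C1[C@H](/C(C)=C/OCc2ccc(OC)cc2)[C@@H](O)[C@H](C(C)C)CC1 | intermediate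
15 | (2R,3S,4S)-3-[(tert-butyldimethylsilyl)oxy]-2-[(1E)-1-[(4-methoxyphenyl)methoxy]prop-1-en-2-yl]-4-(propan-2-yl)cyclohexan-1-one | O=C1[C@H](/C(C)=C/OCc2ccc(OC)cc2)[C@@H](O[Si](C)(C)C(C)(C)C)[C@H](C(C)C)CC1 | intermediate
16 | (1R,2R,3S,4S)-3-[(tert-butyldimethylsilyl)oxy]-1-ethenyl-2-[(1E)-1-[(4-methoxyphenyl)methoxy]prop-1-en-2-yl]-4-(propan-2-yl)cyclohexan-1-ol | CC(C)(C)[Si](C)(C)O[C@@H]1[C@@H](/C(C)=C/OCc2ccc(OC)cc2)[C@](O)(C=C)CC[C@H]1C(C)C | intermediate
17 | potassium (1R,2R,3S,4S)-3-[(tert-butyldimethylsilyl)oxy]-1-ethenyl-2-[(1E)-1-[(4-methoxyphenyl)methoxy]prop-1-en-2-yl]-4-(propan-2-yl)cyclohexan-1-olate | CC(C)(C)[Si](C)(C)O[C@@H]1[C@@H](/C(C)=C/OCc2ccc(OC)cc2)[C@]([O-])(C=C)CC[C@H]1C(C)C.[K+] | intermediate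
18 | potassium (1(10)Z,3S,4E,6S,7S)-6-[(tert-butyldimethylsilyl)oxy]-3-[(4-methoxyphenyl)methoxy]-14-norgermacra-1(10),4-dien-10-olate (C-2 trans to C-9) | CC(C)(C)[Si](C)(C)O[C@@H]1/C=C(\C)[C@@H](OCc2ccc(OC)cc2)C/C=C(\[O-])CC[C@H]1C(C)C.[K+] | intermediate
19 | (1(10)Z,3S,4E,6S,7S)-6-[(tert-butyldimethylsilyl)oxy]-3-[(4-methoxyphenyl)methoxy]-14-norgermacra-1(10),4-dien-10-yl trifluoromethanesulfonate (C-2 trans to C-9) | CC(C)(C)[Si](C)(C)O[C@@H]1/C=C(\C)[C@@H](OCc2ccc(OC)cc2)C/C=C(\OS(=O)(=O)C(F)(F)F)CC[C@H]1C(C)C | intermediate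
20 | (1(10)E,3S,4E,6S,7S)-6-[(tert-butyldimethylsilyl)oxy]-3-[(4-methoxyphenyl)methoxy]germacra-1(10),4-diene | CC(C)(C)[Si](C)(C)O[C@@H]1/C=C(\C)[C@@H](OCc2ccc(OC)cc2)C/C=C(\C)CC[C@H]1C(C)C | intermediate
21 | (1(10)E,3S,4E,6S,7S)-3-[(4-methoxyphenyl)methoxy]germacra-1(10),4-dien-6-ol | O[C@@H]1/C=C(\C)[C@@H](OCc2ccc(OC)cc2)C/C=C(\C)CC[C@H]1C(C)C | intermediate
22 | (1(10)E,3S,4R,5R,6S,7S)-4,5-epoxy-3-[(4-methoxyphenyl)methoxy]germacr-1(10)-en-6-ol | O[C@@H]1[C@H]2O[C@]2(C)[C@@H](OCc3ccc(OC)cc3)C/C=C(\C)CC[C@H]1C(C)C | intermediate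
23 | (1(10)E,3S,4R,5S,7S)-4,5-epoxy-3-[(4-methoxyphenyl)methoxy]germacr-1(10)-en-6-one | O=C1[C@H]2O[C@]2(C)[C@@H](OCc3ccc(OC)cc3)C/C=C(\C)CC[C@H]1C(C)C | intermediate
24 | (1(10)E,3S,4R,5R,6R,7S)-4,5-epoxy-3-[(4-methoxyphenyl)methoxy]germacr-1(10)-en-6-ol | O[C@H]1[C@H]2O[C@]2(C)[C@@H](OCc3ccc(OC)cc3)C/C=C(\C)CC[C@H]1C(C)C | intermediate
25 | (1(10)E,3S,4R,5R,6R,7S)-4,5-epoxy-3-[(4-methoxyphenyl)methoxy]germacr-1(10)-en-6-yl acetate | CC(=O)O[C@H]1[C@H]2O[C@]2(C)[C@@H](OCc3ccc(OC)cc3)C/C=C(\C)CC[C@H]1C(C)C | intermediate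
26 | (1(10)E,3S,4R,5R,6R,7S)-6-acetoxy-4,5-epoxygermacr-1(10)-en-3-ol | CC(=O)O[C@H]1[C@H]2O[C@]2(C)[C@@H](O)C/C=C(\C)CC[C@H]1C(C)C | intermediate
27 | (1(10)E,3S,4R,5R,6R,7S)-6-acetoxy-4,5-epoxygermacr-1(10)-en-3-yl 3-methylbut-2-enoate (CNP0267399.1) | CC(=O)O[C@H]1[C@H]2O[C@]2(C)[C@@H](OC(=O)C=C(C)C)C/C=C(\C)CC[C@H]1C(C)C | target

**Step count.** Total: 17 steps. Longest linear sequence: 15 steps (steps 1, 2 and 5 to 17; steps 3 and 4 make the ynol ether).

**Steps most likely to fail**

Step 9. The rearrangement may leak through a boat-like transition state, or the alkoxide may fragment at the C-5–C-10 bond instead of rearranging, so that the configuration at C-3 or the alkene geometry is eroded. The fallback no longer sets C-3 in the sigmatropic step but by allylic oxidation while C-1=C-10 is still masked as the electron-poor enol triflate. It sets out from 5 and comes back at 19. Suzuki–Miyaura coupling of 5 with commercial 4,4,5,5-tetramethyl-2-(prop-1-en-2-yl)-1,3,2-dioxaborolane would give the dienone F1. The conditions of steps 6 to 9 would then lead through the boryl ketone F2 to the hydroxy ketone F3, the silyl ether F4, the carbinol F5 and, through the potassium alkoxide F6 and the potassium enolate F7, to the enol triflate F8, in which C-3 is a methylene group. SeO2 (cat.) with t-BuOOH in CH2Cl2 (ene reaction, then 2,3-sigmatropic shift) should hydroxylate that methylene group, which sits on the more substituted end of the only electron-rich alkene, from the outer face of the rotamer that the 6α-silyloxy group favours, to give the allylic alcohol F9. p-Methoxybenzylation under neutral conditions (2-[(4-methoxyphenyl)methoxy]-4-methylquinoline, MeOTf, MgO, PhCF3) would return to 19.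

Step 6. Conjugate borylation of the hindered, cross-conjugated dienone may be slow, the aldol-type product may lose water back to 12 during the basic oxidation, or epimerisation at C-5 may stay incomplete. In the fallback the oxygen is brought in as an oxirane and the α-carbon is then reduced. It sets out from 12 and comes back at 14. Nucleophilic epoxidation with t-BuOOH and DBU, anti to the isopropyl group, would give the epoxy ketone F10. SmI2 in THF/MeOH at −78 °C should cleave the Cα–O bond, and protonation of the samarium enolate returns to 14.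

Step 12. The vanadium alkoxide may not reach its preferred geometry inside the ring, so that facial selectivity falls, the carbinol is oxidised to the enone, or the 1(10)-alkene competes. In the fallback a peracid epoxidation is run before the methyl group is in place. It sets out from 19 and comes back at 22. TBAF would give the alcohol F11. m-CPBA (NaHCO3, CH2Cl2, 0 °C), hydrogen-bonded to the hydroxyl on the outer face of the same rotamer, should epoxidise only the 4,5-alkene, because the enol triflate alkene is electron-poor, to give the epoxy alcohol F12. Negishi methylation (MeZnCl, Pd(PPh3)4, THF, rt) returns to 22.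

Further compounds
F1 | step 9 | (4S)-2-(prop-1-en-2-yl)-4-(propan-2-yl)cyclohex-2-en-1-one | O=C1C(C(C)=C)=C[C@H](C(C)C)CC1
F2 | step 9 | (2S,3S,4R)-2-(prop-1-en-2-yl)-4-(propan-2-yl)-3-(4,4,5,5-tetramethyl-1,3,2-dioxaborolan-2-yl)cyclohexan-1-one | O=C1[C@H](C(C)=C)[C@@H](B2OC(C)(C)C(C)(C)O2)[C@H](C(C)C)CC1
F3 | step 9 | (2R,3S,4S)-3-hydroxy-2-(prop-1-en-2-yl)-4-(propan-2-yl)cyclohexan-1-one | O=C1[C@H](C(C)=C)[C@@H](O)[C@H](C(C)C)CC1
F4 | step 9 | (2R,3S,4S)-3-[(tert-butyldimethylsilyl)oxy]-2-(prop-1-en-2-yl)-4-(propan-2-yl)cyclohexan-1-one | O=C1[C@H](C(C)=C)[C@@H](O[Si](C)(C)C(C)(C)C)[C@H](C(C)C)CC1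
F5 | step 9 | (1R,2R,3S,4S)-3-[(tert-butyldimethylsilyl)oxy]-1-ethenyl-2-(prop-1-en-2-yl)-4-(propan-2-yl)cyclohexan-1-ol | CC(C)(C)[Si](C)(C)O[C@@H]1[C@@H](C(C)=C)[C@](O)(C=C)CC[C@H]1C(C)C
F6 | step 9 | potassium (1R,2R,3S,4S)-3-[(tert-butyldimethylsilyl)oxy]-1-ethenyl-2-(prop-1-en-2-yl)-4-(propan-2-yl)cyclohexan-1-olate | CC(C)(C)[Si](C)(C)O[C@@H]1[C@@H](C(C)=C)[C@]([O-])(C=C)CC[C@H]1C(C)C.[K+]
F7 | step 9 | potassium (1(10)Z,4E,6S,7S)-6-[(tert-butyldimethylsilyl)oxy]-14-norgermacra-1(10),4-dien-10-olate | CC(C)(C)[Si](C)(C)O[C@@H]1/C=C(\C)CC/C=C(\[O-])CC[C@H]1C(C)C.[K+]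
F8 | step 9 | (1(10)Z,4E,6S,7S)-6-[(tert-butyldimethylsilyl)oxy]-14-norgermacra-1(10),4-dien-10-yl trifluoromethanesulfonate | CC(C)(C)[Si](C)(C)O[C@@H]1/C=C(\C)CC/C=C(\OS(=O)(=O)C(F)(F)F)CC[C@H]1C(C)C
F9 | step 9 | (1(10)Z,3S,4E,6S,7S)-6-[(tert-butyldimethylsilyl)oxy]-3-hydroxy-14-norgermacra-1(10),4-dien-10-yl trifluoromethanesulfonate | CC(C)(C)[Si](C)(C)O[C@@H]1/C=C(\C)[C@@H](O)C/C=C(\OS(=O)(=O)C(F)(F)F)CC[C@H]1C(C)C
F10 | step 6 | (4S)-2,3-epoxy-2-[(1E)-1-[(4-methoxyphenyl)methoxy]prop-1-en-2-yl]-4-(propan-2-yl)cyclohexan-1-one, oxirane trans to the isopropyl group | O=C1[C@@]2(/C(C)=C/OCc3ccc(OC)cc3)O[C@H]2[C@H](C(C)C)CC1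
F11 | step 12 | (1(10)Z,3S,4E,6S,7S)-6-hydroxy-3-[(4-methoxyphenyl)methoxy]-14-norgermacra-1(10),4-dien-10-yl trifluoromethanesulfonate | O[C@@H]1/C=C(\C)[C@@H](OCc2ccc(OC)cc2)C/C=C(\OS(=O)(=O)C(F)(F)F)CC[C@H]1C(C)C
F12 | step 12 | (1(10)Z,3S,4R,5R,6S,7S)-4,5-epoxy-6-hydroxy-3-[(4-methoxyphenyl)methoxy]-14-norgermacr-1(10)-en-10-yl trifluoromethanesulfonate | O[C@@H]1[C@H]2O[C@]2(C)[C@@H](OCc3ccc(OC)cc3)C/C=C(\OS(=O)(=O)C(F)(F)F)CC[C@H]1C(C)C
A1 | direct plan | rac-(2E,6E)-1-[(tert-butyldimethylsilyl)oxy]-3,7,11-trimethyldodeca-2,6,10-trien-4-ol | OC(C/C=C(\C)CCC=C(C)C)/C(C)=C/CO[Si](C)(C)C(C)(C)C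
A2 | direct plan | (2R,3R,4R,6E)-1-[(tert-butyldimethylsilyl)oxy]-2,3-epoxy-3,7,11-trimethyldodeca-6,10-dien-4-ol | CC(C)(C)[Si](C)(C)OC[C@H]1O[C@]1(C)[C@H](O)C/C=C(\C)CCC=C(C)C
A3 | direct plan | (2R,3R,4S,6E)-1-[(tert-butyldimethylsilyl)oxy]-2,3-epoxy-3,7,11-trimethyldodeca-6,10-dien-4-yl 3-methylbut-2-enoate | CC(C)(C)[Si](C)(C)OC[C@H]1O[C@]1(C)[C@@H](OC(=O)C=C(C)C)C/C=C(\C)CCC=C(C)C
A4 | direct plan | (2S,3R,4S,6E,10RS)-10-chloro-2,3-epoxy-3,7,11-trimethyl-1-oxododeca-6,11-dien-4-yl 3-methylbut-2-enoate | O=C[C@H]1O[C@]1(C)[C@@H](OC(=O)C=C(C)C)C/C=C(\C)CCC(Cl)C(C)=C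
A5 | direct plan | (1(10)E,3S,4R,5R,6R,7S)-4,5-epoxy-6-hydroxygermacra-1(10),11-dien-3-yl 3-methylbut-2-enoate | O[C@H]1[C@H]2O[C@]2(C)[C@@H](OC(=O)C=C(C)C)C/C=C(\C)CC[C@H]1C(C)=C
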